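(The constants used here are those of an exercise; no experiment stands behind them.)

At each meeting with the starting material, catalyst intermediate A goes 932 times faster towards catalyst intermediate B than towards spent catalyst.

    catalyst intermediate B → catalyst intermediate C (k1 = 7.9 s⁻¹)
    starting material + catalyst intermediate A → spent catalyst (k2 = 0.073 M⁻¹ s⁻¹)
    starting material + catalyst intermediate A ⇌ catalyst intermediate B (K3 = 160 M⁻¹, k3 = 68 M⁻¹ s⁻¹)
    reagent + free catalyst → catalyst intermediate A (k4 = 5500 M⁻¹ s⁻¹)
    free catalyst + by-product ⇌ idle complex (K5 = 1200 M⁻¹, k5 = 3.1 M⁻¹ s⁻¹)
    catalyst intermediate C → by-product + catalyst intermediate D (k6 = 0.74 s⁻¹)
    catalyst intermediate D → free catalyst + target (k7 = 0.77 s⁻¹)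

| setting | eta | beta | theta | delta |
|---|---|---|---|---|
| starting material | 10 mM | 10 mM (fed, over 40.0 min) | 10 mM | 10 mM |
| reagent | 10.0 mM | 10.0 mM | 10.0 mM | 10.0 mM |
| free catalyst | 10 µM | 10 µM | 10 µM | 10 µM |
| remark | one stirred flow tank at steady state, fed with the mixture as stated, mean residence time 250 min | a stirred flask in which starting material is dosed at a steady rate over 40.0 min without added volume, worked up at 50 min | one stirred flow tank at steady state, fed with the mixture as stated, mean residence time 50 min | everything together in a closed stirred flask, run for 50 min |
| time |  | 50 min |  | 50 min |

- the set-up with the highest amount of target at the outlet or at the end, in percent of the starting material put in ("none" if the first two lie within 2 percentage points) (eta / beta / theta / delta / none)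
- amount of target at the outlet or at the end, in percent of the starting material put in, eta
- amount of target at the outlet or at the end, in percent of the starting material put in, beta
- amount of target at the outlet or at the end, in percent of the starting material put in, theta
- amount of target at the outlet or at the end, in percent of the starting material put in, delta

- what is said of by-product includes idle complex
- the stated concentrations are those of everything mixed, before any reaction; amounts are the same in each set-up
- the feed brings no volume worth counting
- run time (beta): 50 min

Both roads are first order in c(starting material) and in c(catalyst intermediate A), so their ratio does not drift as c(starting material) falls. But catalyst intermediate B can return. Its way back runs at 0.425 s⁻¹ against 7.9 s⁻¹ forward, so 94.9% of it passes on, and the objection costs little. Each catalyst then gives on average 884 turnovers: this is the lifetime turnover number, the target made per catalyst before it ends as spent catalyst. With the charge of catalyst, the ceiling on target is 88.4% of the starting material.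

A ceiling is not a yield, though. At the charge, one cycle takes about 4.12 s, so the 50 min of delta hold 728 cycles, fewer than the lifetime number. The cycle also lengthens as c(starting material) falls.

The tank can be tested by trial. Surviving catalyst is the charge less target divided by the lifetime number, and output is surviving catalyst times residence time over cycle time. In eta, at half conversion, this gives 11.7 mM, more than the 5.00 mM supposed. At a conversion of 0.7 it gives 4.13 mM, less than the 7.00 mM supposed. So the reckoning puts eta between those two conversions. The same trial for theta, at half conversion and with its shorter residence time, gives 2.33 mM, so the reckoning puts theta below half. The reckoning goes no further, and it does not place beta or delta.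

The forecast gives a single figure for each flask: 62% for eta, 34.5% for beta, 34.5% for theta and 43.5% for delta, with eta best. Its ground is that a small share of turnovers “kill the catalyst whatever the starting-material level”.

The simulation gives eta as best, with 61.9% for eta, 34.7% for beta, 34.6% for theta and 43.7% for delta. With the step to spent catalyst struck out, eta gives 87.7%. At 884 turnovers per catalyst, the target of eta stands for 7.01 µM of spent catalyst, 70.1% of the catalyst charged. The target of theta stands for 3.91 µM of spent catalyst, 39.1% of the catalyst charged.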